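**Strategy.** The cyclopentane C4–C5–C6–C7–C16 (trinervitane numbering, see remark) is bare, but C7 carries the sp2 carbon C8. It is therefore drawn from a cyclohexane that still holds C8 between C7 and C6. A catalytic asymmetric quinone Diels–Alder reaction gives the cis-decalin (ring A plus ring C4–C5–C6–C8–C7–C16) with an endo C7–O bond. A temporary O3–C8 ether bridge locks this ring as a boat. Triflation of 7-OH then triggers a semipinacol shift of C6 from C8 to C7. The ring contracts, C7 is inverted to its concave configuration, C8 emerges as a methyl ketone and the bridge opens. Two Nozaki–Hiyama–Kishi couplings with (S)-citronellal build the eleven-membered ring.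

Key step: step 8

Remark on labels: reading the target SMILES from the left, the atoms are C19=C8, C9(OAc), C10, C11, C12(CH3-20), C13, C14(OAc), C1, C15(CH3-17), C16, C7, C6, C5, C4(CH3-18), C3(OH), C2(OAc). Ring A = C1–C2–C3–C4–C16–C15. "Top" is the face of the bicyclic core that bears H-16 and CH3-18. "Bottom" is the opposite, concave face.

Step 1
Reactants: 1 2-methoxy-6-methylphenol
Product: 2 2-methoxy-6-methyl-1,4-benzoquinone
Conditions: O2 (1 atm), Co(salen) (5 mol %), DMF, 23 °C
Reagents that add atoms: dioxygen O=O
Why: Cobalt–salen catalysed aerobic phenol-to-para-quinone oxidation, in which only the free para position of the 2,6-disubstituted phenol can be attacked.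

Step 2
Reactants: 3 tiglic aldehyde, (E)-2-methylbut-2-enal
Product: 4 (1E)-2-methyl-1-(triethylsilyloxy)buta-1,3-diene
Conditions: TESOTf, Et3N, Et2O, 0 °C
Reagents that add atoms: triethylsilyl triflate CC[Si](CC)(CC)OS(=O)(=O)C(F)(F)F
Why: Soft enolisation (O-silylation, then γ-deprotonation) of the s-trans enal should give the (1E)-dienol silyl ether, the geometry that is reactive in a Diels–Alder reaction.

Step 3
Reactants: 2 2-methoxy-6-methyl-1,4-benzoquinone; 4 (1E)-2-methyl-1-(triethylsilyloxy)buta-1,3-diene
Product: 5 endo adduct, (4aS,5S,8aS)-2-methoxy-6,8a-dimethyl-5-(triethylsilyloxy)-4a,5,8,8a-tetrahydronaphthalene-1,4-dione (H-7, H-16 and CH3-18 on top, 7-OTES on the bottom)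
Conditions: chiral diphenylprolinol-derived B-(o-tolyl)oxazaborolidinium triflimide (20 mol %, antipode chosen for the 4S,16S series), CH2Cl2, −78 °C
Reagents that add atoms: none
Why: Enantioselective oxazaborolidinium-catalysed quinone Diels–Alder reaction, in which the cation binds the more basic, unhindered vinylogous-ester carbonyl C15=O so that C4 becomes the electrophilic terminus and pairs with the nucleophilic CH2 (C5) of the 1-silyloxydiene, the methoxy-bearing alkene stays inert, the endo rule places 7-OTES cis to C15 and C3, and the shielded catalyst face sets C4, C16 and C7 in one event.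

Step 4
Reactants: 5 endo adduct
Product: 6 C3 alcohol of 5 (3-OH on the bottom face, C15 vinylogous ester intact)
Conditions: NaBH4, CeCl3·7H2O, MeOH–CH2Cl2, −78 °C
Reagents that add atoms: none
Why: Luche 1,2-reduction should take the cross-conjugated C3 ketone rather than the vinylogous ester C15=O, and hydride should enter from the open convex top face, which puts 3-OH on the concave bottom face where the bridge needs it.

Step 5
Reactants: 6 C3 alcohol
Product: 7 oxa-caged vinylogous ester (ether bridge O3–C8 on the bottom face, C6 now CH2, CH3-19 on top; ring C4–C5–C6–C8–C7–C16 held as the boat of a 2-oxabicyclo[2.2.2]octane)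
Conditions: Co(II)(salen-tBu) (5 mol %), N-fluoro-2,4,6-trimethylpyridinium triflate, PhSiH3, PhCF3, 23 °C
Reagents that add atoms: none
Why: Mukaiyama-type cobalt-hydride HAT/radical-polar crossover hydroalkoxylation, in which H adds to C6 of the only electron-neutral alkene and the tertiary C8 centre can be captured only from below by the tethered 3-OH, as in the terpineol-to-cineole closure, which sets C8.

Step 6
Reactants: 7 oxa-caged vinylogous ester
Product: 9 caged enone alcohol (C2=O, C1H=C15 bearing CH3-17, free 7-OH on the bottom, O3–C8 bridge kept), via C15 tertiary carbinol 8 (not isolated)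
Conditions: MeLi, CeCl3, THF, −78 °C; then 1 M aq HCl, THF, 23 °C
Reagents that add atoms: methyllithium [Li]C; water O
Why: Stork–Danheiser transposition, in which the weakly basic organocerium reagent adds 1,2 to the vinylogous ester from the open top face and acid then ionises the tertiary allylic alcohol, hydrolyses the enol ether to the transposed enone and removes the TES group, while the tertiary bridging ether should survive.

Step 7
Reactants: 9 caged enone alcohol
Product: 10 caged 1-iodo enone alcohol
Conditions: I2, pyridine, CH2Cl2, 23 °C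
Reagents that add atoms: iodine II
Why: α-Iodination of an enone by the pyridine addition–iodination–elimination sequence functionalises the only enone α-CH, C1.

Step 8
Reactants: 10 caged 1-iodo enone alcohol
Product: 13 cis-hydrindane hydroxy diketone (cyclopentane C4–C5–C6–C7–C16; 7-acetyl on the bottom concave face, H-7 on top; 3-OH on the bottom; ring A 1-iodo-2-enone), via C7 triflate 11 (not isolated), via bicyclic oxocarbenium triflate 12 (not isolated)
Conditions: Tf2O, 2,6-di-tert-butyl-4-methylpyridine, CH2Cl2, −78 to 0 °C; then H2O–THF, 0 °C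
Reagents that add atoms: water O
Why: O-Triflation turns the bottom-face 7-OH into a leaving group that, in the rigid 2-oxabicyclo[2.2.2]octane, is antiperiplanar to the C8–C6 bond, which is itself antiperiplanar to a lone pair of the bridging oxygen, so ionisation, 1,2-shift of C6 from C8 to C7 and formation of oxocarbenium ion 12 should be one push–pull event, after which water adds to C8 and cleaves the C8–O3 bond to give the methyl ketone and free 3-OH. The closest known reaction type is the semipinacol ring contraction of 2-sulfonyloxy tertiary carbinol derivatives to acylcyclopentanes, here with an ether oxygen as the donor. The five-membered ring C4–C5–C6–C7–C16 is closed by a suprafacial Wagner–Meerwein 1,2-alkyl shift out of the six-membered ring C4–C5–C6–C8–C7–C16, not by a cyclisation. C7 is the only stereocentre formed, and it is formed with inversion, so the endo C7–O bond of the Diels–Alder step is translated into the contra-thermodynamic arrangement with H-7 on top and C8 on the concave face, cis to C15. The step needs migration of C6 rather than of CH3-19 or oxygen and no elimination, which the cage secures because CH3-19 and O3 are gauche to the leaving group and no C–H bond is antiperiplanar to it across the eclipsed C7–C16 bond. C3, C4 and C16 are untouched, and the non-nucleophilic base should keep the new epimerisable ketone from enolising.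

Step 9
Reactants: 13 cis-hydrindane hydroxy diketone; 14 (S)-citronellal
Product: 15 (14S)-allylic alcohol (C1–C14 bond formed; chain C14–C9 with 12S methyl and terminal isopropylidene)
Conditions: CrCl2 (4 equiv), NiCl2 (2 mol %), chiral oxazoline–sulfonamide ligand, Et3N, THF, 23 °C
Reagents that add atoms: none
Why: Nozaki–Hiyama–Kishi coupling, in which the alkenylchromium species made from the C1–I bond adds only to the aldehyde and leaves both ketones and the free hydroxyl alone, and the chiral ligand on chromium sets C14 (S) by reagent control, while C12 is bought with citronellal.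

Step 10
Reactants: 15 (14S)-allylic alcohol
Product: 16 3,14-bis(triethylsilyl) ether
Conditions: TESOTf (2.3 equiv), 2,6-lutidine, CH2Cl2, −78 °C
Reagents that add atoms: triethylsilyl triflate CC[Si](CC)(CC)OS(=O)(=O)C(F)(F)F
Why: O-Silylation with the reactive silyl triflate covers the allylic 14-OH and the hindered 3-OH in one operation, so that only C–H acids remain for the next step.

Step 11
Reactants: 16 3,14-bis(triethylsilyl) ether
Product: 17 C8 enol triflate (C7–C8(OTf)=C19H2)
Conditions: KHMDS (1.05 equiv), THF, −78 °C; N-(5-chloro-2-pyridyl)bis(trifluoromethanesulfonimide)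
Reagents that add atoms: N-(5-chloro-2-pyridyl)bis(trifluoromethanesulfonimide) O=S(=O)(N(c1ccc(Cl)cn1)S(=O)(=O)C(F)(F)F)C(F)(F)F
Why: Kinetic enolate formation and O-sulfonylation, in which the bulky amide base should deprotonate the unhindered CH3-19 faster than C7-H, C3-H or the vinylogous positions of the enone, and triflyl transfer fixes the 1,1-disubstituted enol triflate, after which C7 can no longer epimerise.

Step 12
Reactants: 17 C8 enol triflate
Product: 19 diol enol triflate with 3-OH on the top face (equatorial) and free 14-OH, via 3-epi diol 18 (not isolated)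
Conditions: Et3N·3HF, MeCN, 23 °C; then DBU, 23 °C, under argon
Reagents that add atoms: none
Why: Fluoride desilylation followed by a Lobry de Bruyn–van Ekenstein type epimerisation, in which the α-ketol equilibrates through its enediolate and the axial bottom-face 3-OH, 1,3-diaxial to C7, should move to the equatorial top face, which sets C3 under thermodynamic control while the conjugated C2 enone stays the most stable ketol isomer.

Step 13
Reactants: 19 diol enol triflate
Product: 20 C9 aldehyde
Conditions: O3, CH2Cl2–MeOH, −78 °C (dye end point); Me2S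
Reagents that add atoms: ozone [O-][O+]=O
Why: Chemoselective ozonolysis, since the electron-rich trisubstituted isopropylidene alkene reacts far faster than the tetrasubstituted enone alkene and the enol triflate.

Step 14
Reactants: 20 C9 aldehyde
Product: 21 tricyclic triol enone (eleven-membered ring closed; 9R-OH next to C8=C19H2)
Conditions: CrCl2 (15 equiv), NiCl2 (1 mol %), DMSO–THF, 2 mM, syringe pump, 23 °C
Reagents that add atoms: none
Why: Intramolecular Nozaki–Hiyama–Kishi reaction under high dilution closes the eleven-membered ring by forming C8–C9 and delivers the 2-methylene-1-ol unit directly, and C9 should arise from addition to the aldehyde face exposed on the periphery of the folded chain, whose shape is fixed by C7, C12 and C14.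

Step 15
Reactants: 21 tricyclic triol enone
Product: 22 tetraol (2-OH on the bottom, trans to the top-face 3-OH)
Conditions: Me4NBH(OAc)3, MeCN–AcOH, −30 °C
Reagents that add atoms: none
Why: Evans–Saksena hydroxyl-directed reduction, in which the acetoxyborohydride exchanges onto the top-face 3-OH (and 14-OH) and hands hydride to the top face of C2=O, giving the bottom-face 2-OH against the steric bias of the axial CH3-18.

Step 16
Reactants: 22 tetraol
Product: 23 CNP0318778.1 (2,9,14-triacetate, free 3-OH)
Conditions: Ac2O (3.5 equiv), pyridine, CH2Cl2, 0 °C, no DMAP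
Reagents that add atoms: acetic anhydride CC(=O)OC(C)=O
Why: Site-selective acylation, in which the secondary alcohols at C2, C9 and C14 are esterified whereas 3-OH, neopentylic next to quaternary C4 and flanked by the new 2-acetate, should stay free.

**Compound list**

1 | 2-methoxy-6-methylphenol | COc1cccc(C)c1O | starting material
2 | 2-methoxy-6-methyl-1,4-benzoquinone | COC1=CC(=O)C=C(C)C1=O | intermediate
3 | tiglic aldehyde | C/C=C(\C)C=O | starting material
4 | (1E)-2-methyl-1-(triethylsilyloxy)buta-1,3-diene | C=C/C(C)=C/O[Si](CC)(CC)CC | intermediate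
5 | endo Diels–Alder adduct (cis-decalin enedione, 7-OTES bottom) | COC1=CC(=O)[C@@H]2[C@H](O[Si](CC)(CC)CC)C(C)=CC[C@]2(C)C1=O | intermediate
6 | C3 alcohol (3-OH bottom) | COC1=CC(=O)[C@@H]2[C@H](O[Si](CC)(CC)CC)C(C)=CC[C@]2(C)[C@@H]1O | intermediate
7 | oxa-caged vinylogous ester (O3–C8 bridge) | COC1=CC(=O)[C@@H]2[C@H](O[Si](CC)(CC)CC)[C@@]3(C)CC[C@]2(C)[C@@H]1O3 | intermediate
8 | C15 tertiary carbinol (CH3-17 top, OH bottom) | COC1=C[C@](C)(O)[C@@H]2[C@H](O[Si](CC)(CC)CC)[C@@]3(C)CC[C@]2(C)[C@@H]1O3 | intermediate
9 | caged enone alcohol | O=C1C=C(C)[C@@H]2[C@H](O)[C@@]3(C)CC[C@]2(C)[C@@H]1O3 | intermediate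
10 | caged 1-iodo enone alcohol | O=C1C(I)=C(C)[C@@H]2[C@H](O)[C@@]3(C)CC[C@]2(C)[C@@H]1O3 | intermediate
11 | C7 triflate | O=C1C(I)=C(C)[C@@H]2[C@H](OS(=O)(=O)C(F)(F)F)[C@@]3(C)CC[C@]2(C)[C@@H]1O3 | intermediate
12 | bicyclic oxocarbenium triflate (ring already contracted) | O=C1C(I)=C(C)[C@@H]2[C@H]3CC[C@]2(C)[C@@H]1[O+]=C3C.[O-]S(=O)(=O)C(F)(F)F | intermediate
13 | cis-hydrindane hydroxy diketone (7-acetyl bottom, 3-OH bottom) | O=C1C(I)=C(C)[C@@H]2[C@H](C(C)=O)CC[C@]2(C)[C@@H]1O | intermediate
14 | (S)-citronellal | CC(C)=CCC[C@H](C)CC=O | starting material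
15 | (14S)-allylic alcohol | CC(C)=CCC[C@H](C)C[C@H](O)C1=C(C)[C@@H]2[C@H](C(C)=O)CC[C@]2(C)[C@H](O)C1=O | intermediate
16 | 3,14-bis(triethylsilyl) ether | CC(C)=CCC[C@H](C)C[C@H](O[Si](CC)(CC)CC)C1=C(C)[C@@H]2[C@H](C(C)=O)CC[C@]2(C)[C@H](O[Si](CC)(CC)CC)C1=O | intermediate
17 | C8 enol triflate | CC(C)=CCC[C@H](C)C[C@H](O[Si](CC)(CC)CC)C1=C(C)[C@@H]2[C@H](C(=C)OS(=O)(=O)C(F)(F)F)CC[C@]2(C)[C@H](O[Si](CC)(CC)CC)C1=O | intermediate
18 | 3-epi diol enol triflate (3-OH bottom) | CC(C)=CCC[C@H](C)C[C@H](O)C1=C(C)[C@@H]2[C@H](C(=C)OS(=O)(=O)C(F)(F)F)CC[C@]2(C)[C@H](O)C1=O | intermediate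
19 | diol enol triflate (3-OH top) | CC(C)=CCC[C@H](C)C[C@H](O)C1=C(C)[C@@H]2[C@H](C(=C)OS(=O)(=O)C(F)(F)F)CC[C@]2(C)[C@@H](O)C1=O | intermediate
20 | C9 aldehyde | O=CCC[C@H](C)C[C@H](O)C1=C(C)[C@@H]2[C@H](C(=C)OS(=O)(=O)C(F)(F)F)CC[C@]2(C)[C@@H](O)C1=O | intermediate
21 | tricyclic triol enone | C=C1[C@H](O)CC[C@H](C)C[C@H](O)C2=C(C)[C@@H]3[C@H]1CC[C@]3(C)[C@@H](O)C2=O | intermediate
22 | tetraol | C=C1[C@H](O)CC[C@H](C)C[C@H](O)C2=C(C)[C@@H]3[C@H]1CC[C@]3(C)[C@@H](O)[C@@H]2O | intermediate
23 | CNP0318778.1 | C=C1[C@H](OC(C)=O)CC[C@H](C)C[C@H](OC(C)=O)C2=C(C)[C@@H]3[C@H]1CC[C@]3(C)[C@@H](O)[C@@H]2OC(C)=O | target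

Total step count: 16. Longest linear sequence: 15 steps (from 1 or from 3).

**Steps most likely to fail**

1. Step 8. The C7 triflate may ionise without migration of C6, through cleavage of the bridging ether, displacement of triflate, or loss of a proton from the cation with scrambling of C7. The fallback gives up the cage and uses a free tertiary alcohol with aluminium push–pull activation. It sets out from 6 and comes back at 13.
   - The 3-OH is silylated (TBSOTf, 2,6-lutidine) to the 3-O-TBS ether F1.
   - Mukaiyama hydration (Mn(dpm)3, PhSiH3, O2) gives the unbridged C8 tertiary alcohol F2.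
   - MeLi/CeCl3 gives the C15 carbinol F3, which aqueous HCl converts into the enone 7,8-diol F4.
   - I2/pyridine gives the iodo enone diol F5, and MsCl/Et3N gives the C7 mesylate F6.
   - Et2AlCl forms an aluminium alkoxide that chelates the mesylate and should drive the hydroxy-mesylate semipinacol contraction to the 3-O-TBS acetylhydrindane F7.
   - HF·pyridine returns to 13.

2. Step 14. Closure of the eleven-membered ring may lose to oligomerisation or to reduction of the triflate, and the aldehyde face may be poorly differentiated. The fallback changes the ring-closing reaction. It sets out from 19 and comes back at 21.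
   - TBAF·3H2O in DMF eliminates triflate to the terminal alkyne F8.
   - Ozonolysis of the isopropylidene group gives the ynal F9.
   - Nickel(0)/bulky N-heterocyclic carbene/Et3SiH reductive alkyne–aldehyde macrocyclisation, with C–C bond formation at the internal alkyne carbon, gives the 9-O-triethylsilyl macrocycle F10.
   - Et3N·3HF converts F10 into 21.

3. Step 5. Hydrogen-atom transfer may go to the vinylogous-ester alkene, or the C8 cation equivalent may be consumed by a hydride shift from C7 before the hindered 3-OH reaches it. The fallback replaces the radical-polar process by a polar anti addition. It sets out from 6 and comes back at 7.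
   - Hg(OCOCF3)2 in THF, then aqueous NaCl, gives by intramolecular alkoxymercuration (mercury on top at C6, O3 from below at C8) the organomercurial chloride F11.
   - Alkaline NaBH4 demercurates F11 to 7.

**Further compounds**

F1 | step 8 | 3-O-TBS ether of 6 | COC1=CC(=O)[C@@H]2[C@H](O[Si](CC)(CC)CC)C(C)=CC[C@]2(C)[C@@H]1O[Si](C)(C)C(C)(C)C
F2 | step 8 | unbridged C8 tertiary alcohol (8-OH top) | COC1=CC(=O)[C@@H]2[C@H](O[Si](CC)(CC)CC)[C@@](C)(O)CC[C@]2(C)[C@@H]1O[Si](C)(C)C(C)(C)C
F3 | step 8 | C15 carbinol | COC1=C[C@](C)(O)[C@@H]2[C@H](O[Si](CC)(CC)CC)[C@@](C)(O)CC[C@]2(C)[C@@H]1O[Si](C)(C)C(C)(C)C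
F4 | step 8 | enone 7,8-diol | O=C1C=C(C)[C@@H]2[C@H](O)[C@@](C)(O)CC[C@]2(C)[C@@H]1O[Si](C)(C)C(C)(C)C
F5 | step 8 | iodo enone diol | O=C1C(I)=C(C)[C@@H]2[C@H](O)[C@@](C)(O)CC[C@]2(C)[C@@H]1O[Si](C)(C)C(C)(C)C
F6 | step 8 | C7 mesylate | O=C1C(I)=C(C)[C@@H]2[C@H](OS(C)(=O)=O)[C@@](C)(O)CC[C@]2(C)[C@@H]1O[Si](C)(C)C(C)(C)C
F7 | step 8 | 3-O-TBS acetylhydrindane | O=C1C(I)=C(C)[C@@H]2[C@H](C(C)=O)CC[C@]2(C)[C@@H]1O[Si](C)(C)C(C)(C)C
F8 | step 14 | terminal alkyne | CC(C)=CCC[C@H](C)C[C@H](O)C1=C(C)[C@@H]2[C@H](C#C)CC[C@]2(C)[C@@H](O)C1=O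
F9 | step 14 | ynal | O=CCC[C@H](C)C[C@H](O)C1=C(C)[C@@H]2[C@H](C#C)CC[C@]2(C)[C@@H](O)C1=O
F10 | step 14 | 9-O-triethylsilyl macrocycle | C=C1[C@H](O[Si](CC)(CC)CC)CC[C@H](C)C[C@H](O)C2=C(C)[C@@H]3[C@H]1CC[C@]3(C)[C@@H](O)C2=O
F11 | step 5 | organomercurial chloride (HgCl on top at C6) | COC1=CC(=O)[C@@H]2[C@H](O[Si](CC)(CC)CC)[C@@]3(C)[C@@H]([Hg]Cl)C[C@]2(C)[C@@H]1O3
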